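Retrosynthesis cuts the two S–O bonds (O3, O4'), then O1–C2 of ring C, then C4a–C5 of ring A, then C4–C4a (pyrone methyl to ester) and C2–C3 (aldol).
Enabling feature: ring A (C4a, C5, C6, C7, C8, C8a) is a phloroglucinol oxygenated at C5, C7 and C8a and acylated at C4a by C4. This is the alternating pattern of a folded tri-β-keto ester, and a 4-hydroxy-2-pyrone can store C5 to C8a of that chain.
Forward order: ring B aldehyde plus allyloxyacetate (C2–C3), oxidation and ketalisation of C2, acylation of the triacetic acid lactone dianion (C4–C4a), Claisen folding to ring A (C4a–C5), acid closure of ring C (O1–C2).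
C2 is carried as a dioxolane through chain assembly and folding, so C3–H is never the most acidic site. O3 and O4' travel as allyl ethers and O3', O5, O7 as benzyl ethers, so only the two sulfation sites are bared.
Stereochemistry: the target has no stereocentre. C2 and C3 are stereogenic only in passing (racemic, uncontrolled) and both are sp2 after step 9.

Key step: step 8

Assumption: the target is taken as the free bis(hydrogen sulfate) as drawn. Aryl hydrogen sulfates hydrolyse under their own acidity, so the esters are carried as triethylammonium salts and protonated only in the last operation, cold, on a sulfonic acid resin.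

Step 1
Reactants: 1 3,4-dihydroxybenzaldehyde
Product: 2 4-(allyloxy)-3-hydroxybenzaldehyde
Conditions: allyl bromide (1.05 equiv), NaHCO3, DMF, 40 °C
Reagents that add atoms: allyl bromide, C=CCBr
Why: Williamson ether synthesis in which the weak base ionises mainly the 4-OH, the more acidic phenol because it is para to the formyl group, so one equivalent of halide should end up on O-4.

Step 2
Reactants: 2 4-(allyloxy)-3-hydroxybenzaldehyde
Product: 3 4-(allyloxy)-3-(benzyloxy)benzaldehyde
Conditions: BnBr, K2CO3, DMF, rt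
Reagents that add atoms: benzyl bromide, BrCc1ccccc1
Why: Williamson ether synthesis on the only remaining phenol, under conditions to which the aldehyde and the allyl ether are inert.

Step 3
Reactants: 4 ethyl glycolate
Product: 5 ethyl 2-(allyloxy)acetate
Conditions: NaH, allyl bromide, THF, 0 °C to rt
Reagents that add atoms: allyl bromide, C=CCBr
Why: Williamson ether synthesis of a primary alkoxide with a reactive allylic halide, started cold so that O-alkylation outruns transesterification of the glycolate.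

Step 4
Reactants: 5 ethyl 2-(allyloxy)acetate; 3 4-(allyloxy)-3-(benzyloxy)benzaldehyde
Product: 7 ethyl 2-(allyloxy)-3-[4-(allyloxy)-3-(benzyloxy)phenyl]-3-hydroxypropanoate (syn/anti mixture of racemates), via lithium ester enolate 6 (not isolated)
Conditions: LiN(iPr)2, THF, −78 °C; then 3; AcOH quench at −78 °C
Reagents that add atoms: none
Why: Crossed aldol addition of a preformed lithium ester enolate to a non-enolisable aldehyde, held at −78 °C so that the [2,3]-Wittig shift of the allyloxy enolate stays frozen; the two new stereocentres arise without control, which is harmless because one is erased in step 5 and the other in step 9.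

Step 5
Reactants: 7 ethyl 2-(allyloxy)-3-[4-(allyloxy)-3-(benzyloxy)phenyl]-3-hydroxypropanoate
Product: 8 ethyl 2-(allyloxy)-3-[4-(allyloxy)-3-(benzyloxy)phenyl]-3-oxopropanoate (racemic)
Conditions: Dess–Martin periodinane, CH2Cl2, 0 °C to rt
Reagents that add atoms: none
Why: Dess–Martin oxidation of a secondary benzylic alcohol to the aryl ketone under neutral conditions that spare allyl and benzyl ethers and merge both diastereomers into one racemate.

Step 6
Reactants: 8 ethyl 2-(allyloxy)-3-[4-(allyloxy)-3-(benzyloxy)phenyl]-3-oxopropanoate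
Product: 9 ethyl 2-(allyloxy)-2-{2-[4-(allyloxy)-3-(benzyloxy)phenyl]-1,3-dioxolan-2-yl}acetate (racemic)
Conditions: (Me3SiOCH2)2, Me3SiOTf (cat.), CH2Cl2, −78 to 0 °C; pyridine quench
Reagents that add atoms: 1,2-bis(trimethylsilyloxy)ethane, C[Si](C)(C)OCCO[Si](C)(C)C
Why: Noyori ketalisation, driven by formation of hexamethyldisiloxane and run cold, should convert even this α-branched aryl ketone, whose α-ester and α-alkoxy groups favour the ketal; the dioxolane removes the acidic 1,3-dicarbonyl proton and takes C2 out of all later carbonyl chemistry.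

Step 7
Reactants: 10 4-hydroxy-6-methyl-2H-pyran-2-one (triacetic acid lactone); 9 ethyl 2-(allyloxy)-2-{2-[4-(allyloxy)-3-(benzyloxy)phenyl]-1,3-dioxolan-2-yl}acetate
Product: 12 6-[3-(allyloxy)-3-{2-[4-(allyloxy)-3-(benzyloxy)phenyl]-1,3-dioxolan-2-yl}-2-oxopropyl]-4-hydroxy-2H-pyran-2-one (racemic), via dilithio pyrone dianion 11 (not isolated)
Conditions: 10 (2.5 equiv), LiN(iPr)2 (5.2 equiv), THF, −78 to 0 °C; then 9, −78 to −10 °C; cold 1 M HCl to pH 3
Reagents that add atoms: none
Why: Claisen-type C-acylation of the pyrone dianion, which reacts at its last-formed and most basic site (the 6-CH2 carbanion) with the inductively activated α-alkoxy ester, as is known for ketal-masked β-keto esters and such polyanions; surplus dianion deprotonates the more acidic product and prevents a second addition.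

Step 8
Reactants: 12 6-[3-(allyloxy)-3-{2-[4-(allyloxy)-3-(benzyloxy)phenyl]-1,3-dioxolan-2-yl}-2-oxopropyl]-4-hydroxy-2H-pyran-2-one
Product: 14 2-(allyloxy)-2-{2-[4-(allyloxy)-3-(benzyloxy)phenyl]-1,3-dioxolan-2-yl}-1-(2,4,6-trihydroxyphenyl)ethan-1-one (racemic), via open-chain triketo methyl ester 13 (not isolated)
Conditions: Mg(OMe)2 (8 equiv), MeOH, reflux, under argon; cold 1 M HCl to pH 4
Reagents that add atoms: none
Why: Divalent magnesium binds the pyrone oxygens and delivers methoxide to the lactone carbonyl (the future C5), so the ring opens to the chelated chain 13, in which the C4a methylene lying between the C4 and C8a carbonyls is ionised, adds to the C5 ester carbonyl and expels methoxide; the cyclic trione then enolises three times to the phenol. The closest known reaction type is the biomimetic Claisen (Dieckmann-type) cyclisation of 6-(2-oxoalkyl)-4-hydroxy-2-pyrones and of 3,5,7-trioxo esters to 2-acylphloroglucinols under Mg(OMe)2. Ring A closes in a 6-(enolexo)-exo-trig mode and C4a–C5 is the only skeletal bond formed. No stereocentre is created, and the racemic C3 centre is left alone because C4 is engaged first in the C4a enolate and then in the acylphenoxide, which keeps C3–H non-acidic and thereby suppresses both β-elimination of the ketal and a sigmatropic shift of the 3-O-allyl group. The selectivity required is Claisen over aldol folding: attack of C8 on C2 is excluded since C2 is a ketal, attack of C6 on C4 is slowed by the crowded C3/C2 neighbourhood of that ketone, and C5 remains an acyl donor because the lactone is opened by methoxide and not by hydroxide. Aromatisation makes the Claisen channel irreversible, so it should drain the equilibrating magnesium enolates.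

Step 9
Reactants: 14 2-(allyloxy)-2-{2-[4-(allyloxy)-3-(benzyloxy)phenyl]-1,3-dioxolan-2-yl}-1-(2,4,6-trihydroxyphenyl)ethan-1-one
Product: 16 3-(allyloxy)-2-[4-(allyloxy)-3-(benzyloxy)phenyl]-5,7-dihydroxy-4H-chromen-4-one, via free 1,3-diketone 15 (not isolated)
Conditions: 2 M aq HCl, THF–MeOH, 55 °C
Reagents that add atoms: none
Why: Acid hydrolysis of the aryl ketal (oxocarbenium ion stabilised by the 4-allyloxyphenyl group) followed by the classical cyclodehydration of a 2-hydroxyaryl 1,3-diketone, in which either of the two equivalent ortho hydroxyls adds to C2 in a 6-exo-trig closure and loss of water gives the conjugated chromenone and erases the C3 stereocentre.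

Step 10
Reactants: 16 3-(allyloxy)-2-[4-(allyloxy)-3-(benzyloxy)phenyl]-5,7-dihydroxy-4H-chromen-4-one
Product: 17 3-(allyloxy)-2-[4-(allyloxy)-3-(benzyloxy)phenyl]-5,7-bis(benzyloxy)-4H-chromen-4-one
Conditions: BnBr (3 equiv), K2CO3, DMF, 70 °C
Reagents that add atoms: benzyl bromide, BrCc1ccccc1
Why: Williamson ether synthesis in which the 7-OH reacts readily and the hydrogen-bonded 5-OH needs the excess halide and the heating, still far below the onset of aryl allyl ether Claisen rearrangement.

Step 11
Reactants: 17 3-(allyloxy)-2-[4-(allyloxy)-3-(benzyloxy)phenyl]-5,7-bis(benzyloxy)-4H-chromen-4-one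
Product: 18 5,7-bis(benzyloxy)-2-[3-(benzyloxy)-4-hydroxyphenyl]-3-hydroxy-4H-chromen-4-one (3',5,7-tri-O-benzylquercetin)
Conditions: Pd(PPh3)4 (5 mol %), morpholine, THF, rt
Reagents that add atoms: none
Why: Tsuji–Trost-type deallylation, in which zerovalent palladium ionises both allyl ethers because the 4'-phenoxide and the flavonol 3-oxide are good leaving groups, morpholine traps the π-allyl complex, and benzyl ethers are inert.

Step 12
Reactants: 18 5,7-bis(benzyloxy)-2-[3-(benzyloxy)-4-hydroxyphenyl]-3-hydroxy-4H-chromen-4-one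
Product: 19 bis(triethylammonium) salt of 3',5,7-tri-O-benzylquercetin 3,4'-bissulfate
Conditions: SO3·NEt3 (6 equiv), DMF, 40 °C; silica, CH2Cl2–MeOH–Et3N
Reagents that add atoms: sulfur trioxide–triethylamine complex, CC[N+](CC)(CC)S(=O)(=O)[O-]
Why: O-sulfation of phenolic and enolic hydroxyls with a sulfur trioxide–amine complex, the standard entry to flavonoid sulfates, with the regiochemistry fixed by the protecting groups since only O-3 and O-4' are free.

Step 13
Reactants: 19 bis(triethylammonium) salt of 3',5,7-tri-O-benzylquercetin 3,4'-bissulfate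
Product: 21 quercetin 3,4'-bissulfate, via debenzylated bis(triethylammonium) salt 20 (not isolated)
Conditions: H2 (1 atm), Pd/C, MeOH, rt; filter; sulfonic acid cation-exchange resin (H+ form), H2O–MeOH, 0 °C; freeze-dry
Reagents that add atoms: none
Why: Catalytic hydrogenolysis of aryl benzyl ethers, to which sulfate monoester salts and the tetrasubstituted C2=C3 bond are inert, followed by cation exchange that swaps triethylammonium for protons without heating.

Compound list
1 | 3,4-dihydroxybenzaldehyde | O=Cc1ccc(O)c(O)c1 | starting material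
2 | 4-(allyloxy)-3-hydroxybenzaldehyde | O=Cc1ccc(OCC=C)c(O)c1 | intermediate
3 | 4-(allyloxy)-3-(benzyloxy)benzaldehyde | O=Cc1ccc(OCC=C)c(OCc2ccccc2)c1 | intermediate
4 | ethyl glycolate | CCOC(=O)CO | starting material
5 | ethyl 2-(allyloxy)acetate | CCOC(=O)COCC=C | intermediate
6 | lithium enolate of ethyl 2-(allyloxy)acetate (formed in situ) | [Li+].CCOC([O-])=COCC=C | intermediate
7 | ethyl 2-(allyloxy)-3-[4-(allyloxy)-3-(benzyloxy)phenyl]-3-hydroxypropanoate (syn/anti mixture of racemates) | CCOC(=O)C(OCC=C)C(O)c1ccc(OCC=C)c(OCc2ccccc2)c1 | intermediate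
8 | ethyl 2-(allyloxy)-3-[4-(allyloxy)-3-(benzyloxy)phenyl]-3-oxopropanoate (racemic) | CCOC(=O)C(OCC=C)C(=O)c1ccc(OCC=C)c(OCc2ccccc2)c1 | intermediate
9 | ethyl 2-(allyloxy)-2-{2-[4-(allyloxy)-3-(benzyloxy)phenyl]-1,3-dioxolan-2-yl}acetate (racemic) | CCOC(=O)C(OCC=C)C1(OCCO1)c1ccc(OCC=C)c(OCc2ccccc2)c1 | intermediate
10 | 4-hydroxy-6-methyl-2H-pyran-2-one (triacetic acid lactone) | Cc1cc(O)cc(=O)o1 | starting material
11 | dilithio dianion of 4-hydroxy-6-methyl-2H-pyran-2-one (formed in situ) | [Li+].[Li+].[CH2-]c1cc([O-])cc(=O)o1 | intermediate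
12 | 6-[3-(allyloxy)-3-{2-[4-(allyloxy)-3-(benzyloxy)phenyl]-1,3-dioxolan-2-yl}-2-oxopropyl]-4-hydroxy-2H-pyran-2-one (racemic) | O=c1cc(O)cc(CC(=O)C(OCC=C)C2(OCCO2)c2ccc(OCC=C)c(OCc3ccccc3)c2)o1 | intermediate
13 | methyl 8-(allyloxy)-8-{2-[4-(allyloxy)-3-(benzyloxy)phenyl]-1,3-dioxolan-2-yl}-3,5,7-trioxooctanoate (racemic, magnesium chelate in situ, drawn neutral) | COC(=O)CC(=O)CC(=O)CC(=O)C(OCC=C)C1(OCCO1)c1ccc(OCC=C)c(OCc2ccccc2)c1 | intermediate
14 | 2-(allyloxy)-2-{2-[4-(allyloxy)-3-(benzyloxy)phenyl]-1,3-dioxolan-2-yl}-1-(2,4,6-trihydroxyphenyl)ethan-1-one (racemic) | O=C(c1c(O)cc(O)cc1O)C(OCC=C)C1(OCCO1)c1ccc(OCC=C)c(OCc2ccccc2)c1 | intermediate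
15 | 2-(allyloxy)-1-[4-(allyloxy)-3-(benzyloxy)phenyl]-3-(2,4,6-trihydroxyphenyl)propane-1,3-dione (racemic, formed in situ) | O=C(c1ccc(OCC=C)c(OCc2ccccc2)c1)C(OCC=C)C(=O)c1c(O)cc(O)cc1O | intermediate
16 | 3-(allyloxy)-2-[4-(allyloxy)-3-(benzyloxy)phenyl]-5,7-dihydroxy-4H-chromen-4-one | O=c1c(OCC=C)c(-c2ccc(OCC=C)c(OCc3ccccc3)c2)oc2cc(O)cc(O)c12 | intermediate
17 | 3-(allyloxy)-2-[4-(allyloxy)-3-(benzyloxy)phenyl]-5,7-bis(benzyloxy)-4H-chromen-4-one | O=c1c(OCC=C)c(-c2ccc(OCC=C)c(OCc3ccccc3)c2)oc2cc(OCc3ccccc3)cc(OCc3ccccc3)c12 | intermediate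
18 | 5,7-bis(benzyloxy)-2-[3-(benzyloxy)-4-hydroxyphenyl]-3-hydroxy-4H-chromen-4-one | O=c1c(O)c(-c2ccc(O)c(OCc3ccccc3)c2)oc2cc(OCc3ccccc3)cc(OCc3ccccc3)c12 | intermediate
19 | bis(triethylammonium) salt of 3',5,7-tri-O-benzylquercetin 3,4'-bissulfate | O=c1c(OS(=O)(=O)[O-])c(-c2ccc(OS(=O)(=O)[O-])c(OCc3ccccc3)c2)oc2cc(OCc3ccccc3)cc(OCc3ccccc3)c12.CC[NH+](CC)CC.CC[NH+](CC)CC | intermediate
20 | bis(triethylammonium) salt of quercetin 3,4'-bissulfate (formed in situ) | O=c1c(OS(=O)(=O)[O-])c(-c2ccc(OS(=O)(=O)[O-])c(O)c2)oc2cc(O)cc(O)c12.CC[NH+](CC)CC.CC[NH+](CC)CC | intermediate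
21 | quercetin 3,4'-bissulfate | O=c1c(OS(=O)(=O)O)c(-c2ccc(OS(=O)(=O)O)c(O)c2)oc2cc(O)cc(O)c12 | target

Total step count: 13. Longest linear sequence: 12 steps (steps 1, 2 and 4 to 13, from compound 1).

Steps most likely to fail

Step 7. The strongly basic dianion may abstract the C3 proton of the ester, which would trigger β-elimination and open the dioxolane. Addition to a carbonyl next to a neopentyl-like centre may also be too slow.
Fallback (sets out from 9, comes back at 12): the ester acylation is replaced by a fast carbonyl addition and a later oxidation. Reduction of 9 with iBu2AlH (CH2Cl2, −78 °C) should stop at 2-(allyloxy)-2-{2-[4-(allyloxy)-3-(benzyloxy)phenyl]-1,3-dioxolan-2-yl}acetaldehyde F1. Addition of dianion 11 at −78 °C, a known reaction of this dianion with aldehydes, should give 6-[3-(allyloxy)-3-{2-[4-(allyloxy)-3-(benzyloxy)phenyl]-1,3-dioxolan-2-yl}-2-hydroxypropyl]-4-hydroxy-2H-pyran-2-one F2 as a diastereomer mixture. Dess–Martin oxidation of the carbinol should then return ketone 12.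

Step 8. The chain may fold by the aldol mode (C6 onto C4), the deactivated pyrone anion may open incompletely, or the opened chain may break down on work-up.
Fallback (sets out from 5 and 3, comes back at 16): ring A is bought instead of folded.
- Benzene-1,3,5-triol with chloromethyl methyl ether and iPr2NEt gives 1,3,5-tris(methoxymethoxy)benzene F3.
- Directed ortho-lithiation (n-BuLi, THF, 0 °C) and addition to an excess of ester 5 at −78 °C should give 2-(allyloxy)-1-[2,4,6-tris(methoxymethoxy)phenyl]ethan-1-one F4.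
- Enolisation with LiN(iPr)2 at −78 °C and aldol addition to aldehyde 3 should give 2-(allyloxy)-3-[4-(allyloxy)-3-(benzyloxy)phenyl]-3-hydroxy-1-[2,4,6-tris(methoxymethoxy)phenyl]propan-1-one F5.
- Dess–Martin oxidation gives 2-(allyloxy)-1-[4-(allyloxy)-3-(benzyloxy)phenyl]-3-[2,4,6-tris(methoxymethoxy)phenyl]propane-1,3-dione F6.
- The aqueous HCl of step 9 strips the three acetals, passes through 15 and ends at 16.

Step 6. Ketalisation of a hindered ketone conjugated to an electron-rich ring may be sluggish, the ketal may collapse to an enol ether, or the Lewis acid may induce a [3,3] shift in the enol form.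
Fallback (sets out from 8, comes back at 16): C2 is masked by O-alkylation of the enolate instead of by addition to the carbonyl.
- NaH and chloromethyl methyl ether (DMF, 0 °C) should give the non-enolisable ethyl 2-(allyloxy)-3-[4-(allyloxy)-3-(benzyloxy)phenyl]-3-(methoxymethoxy)prop-2-enoate F7 (E/Z mixture).
- Acylation of dianion 11 as in step 7, with a buffered work-up, should give 6-{3-(allyloxy)-4-[4-(allyloxy)-3-(benzyloxy)phenyl]-4-(methoxymethoxy)-2-oxobut-3-en-1-yl}-4-hydroxy-2H-pyran-2-one F8.
- Mg(OMe)2 in MeOH should fold it in the same C4a-to-C5 sense to 2-(allyloxy)-3-[4-(allyloxy)-3-(benzyloxy)phenyl]-3-(methoxymethoxy)-1-(2,4,6-trihydroxyphenyl)prop-2-en-1-one F9.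
- The aqueous HCl of step 9 hydrolyses the enol acetal and closes ring C to 16.

Further compounds
F1 | step 7 | 2-(allyloxy)-2-{2-[4-(allyloxy)-3-(benzyloxy)phenyl]-1,3-dioxolan-2-yl}acetaldehyde (racemic) | O=CC(OCC=C)C1(OCCO1)c1ccc(OCC=C)c(OCc2ccccc2)c1
F2 | step 7 | 6-[3-(allyloxy)-3-{2-[4-(allyloxy)-3-(benzyloxy)phenyl]-1,3-dioxolan-2-yl}-2-hydroxypropyl]-4-hydroxy-2H-pyran-2-one (diastereomer mixture, racemic) | O=c1cc(O)cc(CC(O)C(OCC=C)C2(OCCO2)c2ccc(OCC=C)c(OCc3ccccc3)c2)o1
F3 | step 8 | 1,3,5-tris(methoxymethoxy)benzene | COCOc1cc(OCOC)cc(OCOC)c1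
F4 | step 8 | 2-(allyloxy)-1-[2,4,6-tris(methoxymethoxy)phenyl]ethan-1-one | C=CCOCC(=O)c1c(OCOC)cc(OCOC)cc1OCOC
F5 | step 8 | 2-(allyloxy)-3-[4-(allyloxy)-3-(benzyloxy)phenyl]-3-hydroxy-1-[2,4,6-tris(methoxymethoxy)phenyl]propan-1-one (diastereomer mixture, racemic) | C=CCOC(C(O)c1ccc(OCC=C)c(OCc2ccccc2)c1)C(=O)c1c(OCOC)cc(OCOC)cc1OCOC
F6 | step 8 | 2-(allyloxy)-1-[4-(allyloxy)-3-(benzyloxy)phenyl]-3-[2,4,6-tris(methoxymethoxy)phenyl]propane-1,3-dione (racemic) | C=CCOC(C(=O)c1ccc(OCC=C)c(OCc2ccccc2)c1)C(=O)c1c(OCOC)cc(OCOC)cc1OCOC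
F7 | step 6 | ethyl 2-(allyloxy)-3-[4-(allyloxy)-3-(benzyloxy)phenyl]-3-(methoxymethoxy)prop-2-enoate (E/Z mixture) | CCOC(=O)C(OCC=C)=C(OCOC)c1ccc(OCC=C)c(OCc2ccccc2)c1
F8 | step 6 | 6-{3-(allyloxy)-4-[4-(allyloxy)-3-(benzyloxy)phenyl]-4-(methoxymethoxy)-2-oxobut-3-en-1-yl}-4-hydroxy-2H-pyran-2-one (E/Z mixture) | O=c1cc(O)cc(CC(=O)C(OCC=C)=C(OCOC)c2ccc(OCC=C)c(OCc3ccccc3)c2)o1
F9 | step 6 | 2-(allyloxy)-3-[4-(allyloxy)-3-(benzyloxy)phenyl]-3-(methoxymethoxy)-1-(2,4,6-trihydroxyphenyl)prop-2-en-1-one (E/Z mixture) | O=C(c1c(O)cc(O)cc1O)C(OCC=C)=C(OCOC)c1ccc(OCC=C)c(OCc2ccccc2)c1
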